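**Retrosynthetic overview**

1. Germacrane numbering is used: C6 lactone carbinol, C7 ring-fusion CH, C8 methacrylate carbon, C3 acetate carbon, C4 bearing C15H2OH, C1/C10 oxirane. The enabling feature is that C3(OAc)–C4=C5–C6(O–C12) is a cis-but-2-ene-1,4-diyl diester inside the ten-membered ring, with the carboxyl C12 held on C11–C7 next to C6. This is the retron of an oxidative 1,4-addition of the C12 carboxylate and acetate across a C3=C4–C5=C6 ring diene.
2. Target ⇐ (PMB removal, 1(10)-epoxidation) lactone 26 ⇐ macrocyclic triene acid 25 by palladium-catalysed 1,4-acetoxylactonization. This closes the γ-lactone through O–C6 and sets C6, C3, the C3 acetate and the 4Z alkene in one operation.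
3. 25 ⇐ ring-closing metathesis at C5=C6 (ten-membered ring) ⇐ asymmetric chromium-catalysed 2-(alkoxycarbonyl)allylation (C7–C8, both stereocentres) ⇐ carboalumination/allyl coupling (C1–C2, 1(10)E) ⇐ diene unit from but-2-yne-1,4-diol.
4. Ring order: ten-membered carbocycle (step 12), γ-lactone (step 15), oxirane (step 16).

Key step: step 15

Remark: in step 11 the ligand enantiomer is taken to be the one that directs the allyl unit to the Si face of the aldehyde; this assignment has to be confirmed on the first adduct.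

**Step 1**
Reactants: 1 but-2-yne-1,4-diol
Product: 2 4-[(4-methoxybenzyl)oxy]but-2-yn-1-ol
Conditions: NaH (1.0 equiv), diol 1 (3 equiv), 4-methoxybenzyl chloride (1.0 equiv), n-Bu4NI (cat.), THF/DMF, 0 °C → rt
Reagents that add atoms: 4-methoxybenzyl chloride, COc1ccc(CCl)cc1
Why: Williamson etherification of the mono-alkoxide; the excess of the symmetric diol should suppress the bis-ether.

**Step 2**
Reactants: 2 4-[(4-methoxybenzyl)oxy]but-2-yn-1-ol
Product: 4 (2Z)-3-iodo-4-[(4-methoxybenzyl)oxy]but-2-en-1-ol, via cyclic vinylaluminate 3 (not isolated)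
Conditions: NaAlH2(OCH2CH2OMe)2, THF, 0 °C → rt; then I2, THF, −78 → 0 °C; aq. Rochelle salt
Reagents that add atoms: iodine, II
Why: Hydroxyl-directed trans-hydroalumination of the propargylic alcohol puts hydride on the proximal and aluminium on the distal alkyne carbon, and iodinolysis with retention should give the Z-iodide, which fixes the C3=C4 geometry (C2 cis to the future C5).

**Step 3**
Reactants: 4 (2Z)-3-iodo-4-[(4-methoxybenzyl)oxy]but-2-en-1-ol; 5 tributyl(ethenyl)stannane
Product: 6 (2E)-3-{[(4-methoxybenzyl)oxy]methyl}penta-2,4-dien-1-ol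
Conditions: Pd(PPh3)4 (5 mol %), CuI (10 mol %), DMF, rt
Reagents that add atoms: none
Why: Stille coupling of an alkenyl iodide proceeds with retention of alkene geometry and tolerates the free alcohol.

**Step 4**
Reactants: 6 (2E)-3-{[(4-methoxybenzyl)oxy]methyl}penta-2,4-dien-1-ol
Product: 8 (2E)-1-chloro-3-{[(4-methoxybenzyl)oxy]methyl}penta-2,4-diene, via allylic mesylate 7 (not isolated)
Conditions: MsCl, 2,4,6-collidine, LiCl, DMF, 0 °C
Reagents that add atoms: lithium chloride, [Li+].[Cl-]
Why: Mesylation followed by SN2 displacement with chloride at the primary allylic carbon should give the chloride without allylic transposition or loss of alkene geometry.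

**Step 5**
Reactants: 9 tert-butyl(but-3-yn-1-yloxy)dimethylsilane; 8 (2E)-1-chloro-3-{[(4-methoxybenzyl)oxy]methyl}penta-2,4-diene
Product: 11 tert-butyl{[(3E,6E)-7-{[(4-methoxybenzyl)oxy]methyl}-3-methylnona-3,6,8-trien-1-yl]oxy}dimethylsilane, via alkenylalane 10 (not isolated)
Conditions: AlMe3 (2 equiv), Cp2ZrCl2 (0.25 equiv), ClCH2CH2Cl, rt; then 8, Pd(PPh3)4 (5 mol %), THF, 0 °C → rt
Reagents that add atoms: trimethylaluminium, C[Al](C)C
Why: Negishi zirconium-catalysed syn-carboalumination sets the 1(10)E trisubstituted alkene (methyl and aluminium cis), and the alkenylalane should couple with the allylic chloride under zerovalent palladium at the CH2 terminus with retention of both alkene geometries.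

**Step 6**
Reactants: 11 tert-butyl{[(3E,6E)-7-{[(4-methoxybenzyl)oxy]methyl}-3-methylnona-3,6,8-trien-1-yl]oxy}dimethylsilane
Product: 12 (3E,6E)-7-{[(4-methoxybenzyl)oxy]methyl}-3-methylnona-3,6,8-trien-1-ol
Conditions: PPTS (cat.), MeOH, rt
Reagents that add atoms: none
Why: Mild acid-catalysed methanolysis should remove the primary TBS ether while the PMB ether and the dienes are untouched.

**Step 7**
Reactants: 12 (3E,6E)-7-{[(4-methoxybenzyl)oxy]methyl}-3-methylnona-3,6,8-trien-1-ol
Product: 13 (3E,6E)-7-{[(4-methoxybenzyl)oxy]methyl}-3-methylnona-3,6,8-trienal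
Conditions: Dess–Martin periodinane, NaHCO3, CH2Cl2, 0 °C; used at once
Reagents that add atoms: none
Why: Buffered Dess–Martin oxidation is neutral enough to deliver the β,γ-unsaturated aldehyde without migration of the C1=C10 bond into conjugation.

**Step 8**
Reactants: 14 prop-2-enoyl chloride; 15 2-(trimethylsilyl)ethanol
Product: 16 2-(trimethylsilyl)ethyl prop-2-enoate
Conditions: Et3N, CH2Cl2, 0 °C
Reagents that add atoms: none
Why: Simple acylation of a primary alcohol by an acid chloride.

**Step 9**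
Reactants: 16 2-(trimethylsilyl)ethyl prop-2-enoate; 17 prop-2-enal
Product: 18 2-(trimethylsilyl)ethyl 3-hydroxy-2-methylidenepent-4-enoate (racemic)
Conditions: DABCO (20 mol %), 1,4-dioxane/H2O, rt
Reagents that add atoms: none
Why: Morita–Baylis–Hillman reaction of the acrylate with the aldehyde; the carbinol centre is racemic and is destroyed in step 10.

**Step 10**
Reactants: 18 2-(trimethylsilyl)ethyl 3-hydroxy-2-methylidenepent-4-enoate
Product: 19 2-(trimethylsilyl)ethyl (2Z)-2-(bromomethyl)penta-2,4-dienoate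
Conditions: PBr3 (0.4 equiv), Et2O, 0 °C
Reagents that add atoms: phosphorus tribromide, BrP(Br)Br
Why: Bromination of a Baylis–Hillman alcohol with allylic transposition (SN2') should give the conjugated bromide with the vinyl group trans to the ester, which is the thermodynamically preferred Z isomer.

**Step 11**
Reactants: 13 (3E,6E)-7-{[(4-methoxybenzyl)oxy]methyl}-3-methylnona-3,6,8-trienal; 19 2-(trimethylsilyl)ethyl (2Z)-2-(bromomethyl)penta-2,4-dienoate
Product: 21 2-(trimethylsilyl)ethyl (3R,4R,6E,9E)-3-ethenyl-4-hydroxy-10-{[(4-methoxybenzyl)oxy]methyl}-6-methyl-2-methylidenedodeca-6,9,11-trienoate, via trimethylsilyl ether 20 (not isolated)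
Conditions: CrCl2 (10 mol %), chiral carbazole-bis(oxazoline) ligand (12 mol %), Mn powder, Me3SiCl, i-Pr2NEt (cat.), THF, 0 °C → rt; then 1 M aq. HCl/THF, 0 °C, brief
Reagents that add atoms: none
Why: Catalytic asymmetric Nozaki–Hiyama–Kishi 2-(alkoxycarbonyl)allylation: γ-attack of the Z-configured allylchromium through a chair transition state should place the C7 vinyl group and the C8 hydroxyl syn, and the ligand sets the absolute configuration by Si-face addition (7R, 8R in germacrane numbering).

**Step 12**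
Reactants: 21 2-(trimethylsilyl)ethyl (3R,4R,6E,9E)-3-ethenyl-4-hydroxy-10-{[(4-methoxybenzyl)oxy]methyl}-6-methyl-2-methylidenedodeca-6,9,11-trienoate
Product: 22 2-(trimethylsilyl)ethyl 2-[(1R,2Z,4E,7E,10R)-10-hydroxy-4-{[(4-methoxybenzyl)oxy]methyl}-8-methylcyclodeca-2,4,7-trien-1-yl]prop-2-enoate
Conditions: second-generation Hoveyda–Grubbs catalyst RuCl2(H2IMes)(=CH-C6H4-2-OiPr) (10 mol %), toluene (1 mM), 60 °C, argon sparge
Reagents that add atoms: none
Why: Ring-closing diene–ene metathesis between the two monosubstituted vinyl termini (the trisubstituted and acrylate alkenes are poor partners); the ten-membered ring should enforce the cis C5=C6 bond, and the cis C3=C4 unit already turns the chain back on itself.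

**Step 13**
Reactants: 22 2-(trimethylsilyl)ethyl 2-[(1R,2Z,4E,7E,10R)-10-hydroxy-4-{[(4-methoxybenzyl)oxy]methyl}-8-methylcyclodeca-2,4,7-trien-1-yl]prop-2-enoate; 23 2-methylprop-2-enoic anhydride
Product: 24 2-(trimethylsilyl)ethyl 2-[(1R,2Z,4E,7E,10R)-4-{[(4-methoxybenzyl)oxy]methyl}-8-methyl-10-[(2-methylprop-2-enoyl)oxy]cyclodeca-2,4,7-trien-1-yl]prop-2-enoate
Conditions: Et3N, DMAP (cat.), CH2Cl2, 0 °C → rt
Reagents that add atoms: none
Why: DMAP-catalysed acylation of the secondary alcohol installs the C8 methacrylate of the target after the metathesis, so that it cannot take part in it, and blocks 8,12-lactonization.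

**Step 14**
Reactants: 24 2-(trimethylsilyl)ethyl 2-[(1R,2Z,4E,7E,10R)-4-{[(4-methoxybenzyl)oxy]methyl}-8-methyl-10-[(2-methylprop-2-enoyl)oxy]cyclodeca-2,4,7-trien-1-yl]prop-2-enoate
Product: 25 2-[(1R,2Z,4E,7E,10R)-4-{[(4-methoxybenzyl)oxy]methyl}-8-methyl-10-[(2-methylprop-2-enoyl)oxy]cyclodeca-2,4,7-trien-1-yl]prop-2-enoic acid
Conditions: tris(dimethylamino)sulfonium difluorotrimethylsilicate (1.5 equiv), DMF, 0 °C; dilute aq. HCl to pH 4
Reagents that add atoms: none
Why: Fluoride-induced β-elimination of the 2-(trimethylsilyl)ethyl ester should free the acrylic acid under nearly neutral conditions that spare the methacrylate, the PMB ether and the base-sensitive C7–H.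

**Step 15**
Reactants: 25 2-[(1R,2Z,4E,7E,10R)-4-{[(4-methoxybenzyl)oxy]methyl}-8-methyl-10-[(2-methylprop-2-enoyl)oxy]cyclodeca-2,4,7-trien-1-yl]prop-2-enoic acid
Product: 26 (3aR,4R,6E,9S,10Z,11aR)-9-acetoxy-10-{[(4-methoxybenzyl)oxy]methyl}-6-methyl-3-methylidene-2-oxo-2,3,3a,4,5,8,9,11a-octahydrocyclodeca[b]furan-4-yl 2-methylprop-2-enoate
Conditions: Pd(OAc)2 (10 mol %), 1,4-benzoquinone (25 mol %), MnO2 (2 equiv), LiOAc (2 equiv), AcOH/acetone 1:4, rt, chloride-free
Reagents that add atoms: acetic acid, CC(=O)O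
Why: Divalent palladium binds the s-cis C3=C4–C5=C6 diene, the C12 carboxylate adds to the diene terminus C6 anti to the metal to give an anti,anti-(η3-allyl)palladium unit over C3–C5, and quinone-assisted migration of acetate from palladium to C3 releases zerovalent palladium, which the quinone/MnO2 couple reoxidises. The closest known reaction type is the palladium-catalysed intramolecular 1,4-acetoxylactonization of cyclic dienylacetic acids, which gives the 1,4-trans product under chloride-free conditions. The γ-lactone ring closes in the 5-exo-trig mode through the new O–C6 bond. C6 is controlled by C7: allylic 1,3-strain across the cis C5=C6 bond keeps H7 in the diene plane, so the carboxylate on C11 can reach only one face and the lactone should be trans-fused (6R). C3 is controlled by the metal, which sits on the face opposite the lactone oxygen and delivers acetate from that face (3S), and the 4Z geometry follows from the cis,cis ring diene, whose allyl intermediate cannot isomerise inside the ring. The step needs 1,4- over 1,2-addition and diene over isolated-alkene selectivity: acetate attacks the allyl terminus remote from the electron-withdrawing lactone oxygen, the 1(10)-alkene and both acrylate units are not activated at room temperature, and catalytic quinone with MnO2 limits Diels–Alder loss of the diene.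

**Step 16**
Reactants: 26 (3aR,4R,6E,9S,10Z,11aR)-9-acetoxy-10-{[(4-methoxybenzyl)oxy]methyl}-6-methyl-3-methylidene-2-oxo-2,3,3a,4,5,8,9,11a-octahydrocyclodeca[b]furan-4-yl 2-methylprop-2-enoate
Product: 27 15-O-(4-methoxybenzyl) ether of the target (1R,10R-epoxide)
Conditions: mCPBA (1.1 equiv), NaHCO3, CH2Cl2, 0 °C
Reagents that add atoms: 3-chloroperoxybenzoic acid, OOC(=O)c1cccc(Cl)c1
Why: Prilezhaev epoxidation should select the strained, electron-rich 1(10)E alkene over the 4,5-alkene (deactivated by two allylic acyloxy groups) and the two acrylates; it is stereospecific (E-alkene to trans-epoxide) and peripheral attack on the outer face of the ring alkene is expected to give the 1R,10R isomer, as is usual for 1(10)-germacrenolides.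

**Step 17**
Reactants: 27 15-O-(4-methoxybenzyl) ether of the target
Product: 28 CNP0319155.1
Conditions: DDQ (1.5 equiv), CH2Cl2/pH 7 phosphate buffer 10:1, 0 °C → rt
Reagents that add atoms: none
Why: Oxidative cleavage of the PMB ether under buffered neutral conditions should free the C15 alcohol without opening the epoxide or moving the C3 acetate to C15.

**Compound list**

1 | but-2-yne-1,4-diol | OCC#CCO | starting material
2 | 4-[(4-methoxybenzyl)oxy]but-2-yn-1-ol | COc1ccc(COCC#CCO)cc1 | intermediate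
3 | sodium 2,2-bis(2-methoxyethoxy)-3-{[(4-methoxybenzyl)oxy]methyl}-2,5-dihydro-1,2-oxaluminol-2-uide (cyclic vinylaluminate, O–Al–C=C–CH2 ring) | [Na+].COCCO[Al-]1(OCCOC)OCC=C1COCc1ccc(OC)cc1 | intermediate (not isolated)
4 | (2Z)-3-iodo-4-[(4-methoxybenzyl)oxy]but-2-en-1-ol | OC/C=C(\I)COCc1ccc(OC)cc1 | intermediate
5 | tributyl(ethenyl)stannane | C=C[Sn](CCCC)(CCCC)CCCC | starting material
6 | (2E)-3-{[(4-methoxybenzyl)oxy]methyl}penta-2,4-dien-1-ol | OC/C=C(\C=C)COCc1ccc(OC)cc1 | intermediate
7 | (2E)-3-{[(4-methoxybenzyl)oxy]methyl}penta-2,4-dien-1-yl methanesulfonate | CS(=O)(=O)OC/C=C(\C=C)COCc1ccc(OC)cc1 | intermediate (not isolated)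
8 | (2E)-1-chloro-3-{[(4-methoxybenzyl)oxy]methyl}penta-2,4-diene | ClC/C=C(\C=C)COCc1ccc(OC)cc1 | intermediate
9 | tert-butyl(but-3-yn-1-yloxy)dimethylsilane | C#CCCO[Si](C)(C)C(C)(C)C | starting material
10 | [(1E)-4-{[tert-butyl(dimethyl)silyl]oxy}-2-methylbut-1-en-1-yl]dimethylalumane | C[Al](C)/C=C(\C)CCO[Si](C)(C)C(C)(C)C | intermediate (not isolated)
11 | tert-butyl{[(3E,6E)-7-{[(4-methoxybenzyl)oxy]methyl}-3-methylnona-3,6,8-trien-1-yl]oxy}dimethylsilane | CC(C)(C)[Si](C)(C)OCC/C(C)=C/C/C=C(\C=C)COCc1ccc(OC)cc1 | intermediate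
12 | (3E,6E)-7-{[(4-methoxybenzyl)oxy]methyl}-3-methylnona-3,6,8-trien-1-ol | OCC/C(C)=C/C/C=C(\C=C)COCc1ccc(OC)cc1 | intermediate
13 | (3E,6E)-7-{[(4-methoxybenzyl)oxy]methyl}-3-methylnona-3,6,8-trienal | O=CC/C(C)=C/C/C=C(\C=C)COCc1ccc(OC)cc1 | intermediate
14 | prop-2-enoyl chloride | C=CC(=O)Cl | starting material
15 | 2-(trimethylsilyl)ethanol | C[Si](C)(C)CCO | starting material
16 | 2-(trimethylsilyl)ethyl prop-2-enoate | C=CC(=O)OCC[Si](C)(C)C | intermediate
17 | prop-2-enal | C=CC=O | starting material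
18 | 2-(trimethylsilyl)ethyl 3-hydroxy-2-methylidenepent-4-enoate (racemic) | C=CC(O)C(=C)C(=O)OCC[Si](C)(C)C | intermediate
19 | 2-(trimethylsilyl)ethyl (2Z)-2-(bromomethyl)penta-2,4-dienoate | C=C/C=C(\CBr)C(=O)OCC[Si](C)(C)C | intermediate
20 | O-trimethylsilyl ether of 21 | C=C(C(=O)OCC[Si](C)(C)C)[C@@H](C=C)[C@H](O[Si](C)(C)C)C/C(C)=C/C/C=C(\C=C)COCc1ccc(OC)cc1 | intermediate (not isolated)
21 | 2-(trimethylsilyl)ethyl (3R,4R,6E,9E)-3-ethenyl-4-hydroxy-10-{[(4-methoxybenzyl)oxy]methyl}-6-methyl-2-methylidenedodeca-6,9,11-trienoate | C=C(C(=O)OCC[Si](C)(C)C)[C@@H](C=C)[C@H](O)C/C(C)=C/C/C=C(\C=C)COCc1ccc(OC)cc1 | intermediate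
22 | 2-(trimethylsilyl)ethyl 2-[(1R,2Z,4E,7E,10R)-10-hydroxy-4-{[(4-methoxybenzyl)oxy]methyl}-8-methylcyclodeca-2,4,7-trien-1-yl]prop-2-enoate | C=C(C(=O)OCC[Si](C)(C)C)[C@H]1/C=C\C(COCc2ccc(OC)cc2)=C/C/C=C(C)/C[C@H]1O | intermediate
23 | 2-methylprop-2-enoic anhydride | CC(=C)C(=O)OC(=O)C(C)=C | starting material
24 | 2-(trimethylsilyl)ethyl 2-[(1R,2Z,4E,7E,10R)-4-{[(4-methoxybenzyl)oxy]methyl}-8-methyl-10-[(2-methylprop-2-enoyl)oxy]cyclodeca-2,4,7-trien-1-yl]prop-2-enoate | C=C(C(=O)OCC[Si](C)(C)C)[C@H]1/C=C\C(COCc2ccc(OC)cc2)=C/C/C=C(C)/C[C@H]1OC(=O)C(C)=C | intermediate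
25 | 2-[(1R,2Z,4E,7E,10R)-4-{[(4-methoxybenzyl)oxy]methyl}-8-methyl-10-[(2-methylprop-2-enoyl)oxy]cyclodeca-2,4,7-trien-1-yl]prop-2-enoic acid | C=C(C(=O)O)[C@H]1/C=C\C(COCc2ccc(OC)cc2)=C/C/C=C(C)/C[C@H]1OC(=O)C(C)=C | intermediate
26 | (3aR,4R,6E,9S,10Z,11aR)-9-acetoxy-10-{[(4-methoxybenzyl)oxy]methyl}-6-methyl-3-methylidene-2-oxo-2,3,3a,4,5,8,9,11a-octahydrocyclodeca[b]furan-4-yl 2-methylprop-2-enoate | C=C(C)C(=O)O[C@@H]1C/C(C)=C/C[C@H](OC(C)=O)/C(COCc3ccc(OC)cc3)=C\[C@H]2OC(=O)C(=C)[C@@H]21 | intermediate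
27 | 15-O-(4-methoxybenzyl) ether of the target (1R,10R-epoxide of 26) | C=C(C)C(=O)O[C@@H]1C[C@@]2(C)O[C@@H]2C[C@H](OC(C)=O)/C(COCc3ccc(OC)cc3)=C\[C@H]2OC(=O)C(=C)[C@@H]21 | intermediate
28 | CNP0319155.1: (1R,3S,4Z,6R,7R,8R,10R)-3-acetoxy-1,10-epoxy-15-hydroxy-8-(2-methylprop-2-enoyloxy)germacra-4,11(13)-dien-12,6-olide | C=C(C)C(=O)O[C@@H]1C[C@@]2(C)O[C@@H]2C[C@H](OC(C)=O)/C(CO)=C\[C@H]2OC(=O)C(=C)[C@@H]21 | target

**Step count**

Total steps: 17. Longest linear sequence: 14 steps (steps 1–7, then 11–17); steps 8–10 form a three-step side branch.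

**Three steps most likely to fail**

Step 15. The oxypalladation may take the wrong diene face and give the cis-fused lactone, the quinone may consume the diene by cycloaddition, or acetate may be delivered without the required syn sense. Fallback, from 25 back to 26, keeping the same O–C6 ring closure but with electrophilic selenium: acid 25 with N-(phenylselanyl)phthalimide and catalytic camphorsulfonic acid in CH2Cl2 at −78 °C should give, by anti 5-exo selenolactonization, the 5-(phenylselanyl) trans-lactone F1. Oxidation with H2O2/pyridine at 0 °C gives the allylic selenoxide, whose [2,3]-sigmatropic shift carries oxygen to C3 on the face that held selenium (opposite the lactone oxygen) and, after hydrolysis, the 3-hydroxy-4Z-lactone F2. Acetylation (Ac2O, pyridine, DMAP) returns to 26.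

Step 12. Closure of the ten-membered carbocycle may be slower than oligomerisation, or the ruthenium carbene may attack the internal C3=C4 bond and contract the ring. Fallback, from 21 back to 25, using a temporary ring as a conformational template: 21 with camphorsulfonic acid in CH2Cl2 should lactonise to the cis-8,12-lactone F3, which holds the C6 vinyl group and the C9 chain cis on a five-membered ring. Metathesis under the conditions of step 12 then gives the bicyclic lactone F4. LiOH in THF/H2O opens it to the lithium hydroxy-carboxylate F5, which is alkylated without acidification (allyl bromide, DMF) to the allyl ester F6. Methacrylation as in step 13 gives F7, and Pd(PPh3)4/PhSiH3 removes the allyl group to return to 25.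

Step 11. Enantio- or diastereocontrol may erode with the dienyl bromide, and the β,γ-unsaturated aldehyde may isomerise into conjugation before it is trapped. Fallback, from 19 back to 21, using a closed-transition-state allylboration in place of the chromium chemistry: bromide 19 with B2pin2 and Pd2(dba)3 (cat.) in toluene should give the allylboronate F8. A chiral BINOL-derived phosphoric acid (3,3'-bis(2,4,6-triisopropylphenyl) type, 5 mol %) in toluene at −30 °C then catalyses its addition to aldehyde 13 through a chair transition state (syn adduct from the Z-configured γ-vinyl boronate), and aqueous work-up gives 21.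

**Further compounds**

F1 | step 15 | (3aR,4R,6E,9Z,11S,11aS)-10-{[(4-methoxybenzyl)oxy]methyl}-6-methyl-3-methylidene-2-oxo-11-(phenylselanyl)-2,3,3a,4,5,8,11,11a-octahydrocyclodeca[b]furan-4-yl 2-methylprop-2-enoate (germacrane C5 selenide, Se anti to the lactone oxygen) | C=C(C)C(=O)O[C@@H]1C/C(C)=C/C/C=C(COCc3ccc(OC)cc3)\[C@H]([Se]c4ccccc4)[C@H]2OC(=O)C(=C)[C@@H]21
F2 | step 15 | (3aR,4R,6E,9S,10Z,11aR)-9-hydroxy-10-{[(4-methoxybenzyl)oxy]methyl}-6-methyl-3-methylidene-2-oxo-2,3,3a,4,5,8,9,11a-octahydrocyclodeca[b]furan-4-yl 2-methylprop-2-enoate | C=C(C)C(=O)O[C@@H]1C/C(C)=C/C[C@H](O)/C(COCc3ccc(OC)cc3)=C\[C@H]2OC(=O)C(=C)[C@@H]21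
F3 | step 12 | cis-4-ethenyl-5-[(2E,5E)-6-{[(4-methoxybenzyl)oxy]methyl}-2-methylocta-2,5,7-trien-1-yl]-3-methylideneoxolan-2-one (cis-8,12-lactone of 21) | C=C1C(=O)O[C@H](C/C(C)=C/C/C=C(\C=C)COCc2ccc(OC)cc2)[C@@H]1C=C
F4 | step 12 | cis-fused 8,12-lactone of the ten-membered triene (lactone form of the acid of 22) | C=C1C(=O)O[C@@H]2C/C(C)=C/C/C=C(COCc3ccc(OC)cc3)\C=C/[C@H]12
F5 | step 12 | lithium 2-[(1R,2Z,4E,7E,10R)-10-hydroxy-4-{[(4-methoxybenzyl)oxy]methyl}-8-methylcyclodeca-2,4,7-trien-1-yl]prop-2-enoate | [Li+].C=C(C(=O)[O-])[C@H]1/C=C\C(COCc2ccc(OC)cc2)=C/C/C=C(C)/C[C@H]1O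
F6 | step 12 | prop-2-en-1-yl 2-[(1R,2Z,4E,7E,10R)-10-hydroxy-4-{[(4-methoxybenzyl)oxy]methyl}-8-methylcyclodeca-2,4,7-trien-1-yl]prop-2-enoate | C=CCOC(=O)C(=C)[C@H]1/C=C\C(COCc2ccc(OC)cc2)=C/C/C=C(C)/C[C@H]1O
F7 | step 12 | prop-2-en-1-yl 2-[(1R,2Z,4E,7E,10R)-4-{[(4-methoxybenzyl)oxy]methyl}-8-methyl-10-[(2-methylprop-2-enoyl)oxy]cyclodeca-2,4,7-trien-1-yl]prop-2-enoate | C=CCOC(=O)C(=C)[C@H]1/C=C\C(COCc2ccc(OC)cc2)=C/C/C=C(C)/C[C@H]1OC(=O)C(C)=C
F8 | step 11 | 2-(trimethylsilyl)ethyl (2E)-2-[(4,4,5,5-tetramethyl-1,3,2-dioxaborolan-2-yl)methyl]penta-2,4-dienoate | C=C/C=C(\CB1OC(C)(C)C(C)(C)O1)C(=O)OCC[Si](C)(C)C
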